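From a neighbour of these flasks I carry one habit: before stepping any equation, I turn the constants into times at the charged amounts.

- spring: substrate 1.3 M; reagent 1.56 M; temperature 20 °C; time 15 h
- noon: substrate 1.3 M; reagent 1.56 M; temperature 28 °C; time 15 h

    substrate + reagent → target (k1 = 1.33 × 10⁻⁵ /M/s, Ea1 = 76.0 kJ/mol)
    substrate + 2 reagent → side product (k2 = 5.89 × 10⁻⁶ /M²/s, Ea2 = 72.0 kJ/mol)
    target → over-reaction product (k3 = 7.77 × 10⁻⁶ /s, Ea3 = 101 kJ/mol)
    (constants at 20 °C)

- for a step with 2 of a species take k times the square, and two of it per event
- at 20 °C the constants are as listed, elsewhere as the activation energies make them

* which of the two there is more of at the end, spring (target / over-reaction product)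
* which of the two there is more of at the end, noon (target / over-reaction product)
* target at the end, in percent of the substrate charged, spring
* target at the end, in percent of the substrate charged, noon

The third step is the one arrow into over-reaction product. So the end amount O of over-reaction product is that step's constant k, times the run time t, times M, the mean target over the run. Dividing by P, the target at the end, gives:

O/P = B × M/P, with B = k t

Spring has 0.420 for the burn number B, the third step's rate constant times the run time. At noon the activation energy multiplies k by 3.01, so B is 1.26.

I have two ways to M/P. A target flat through the run gives one, and a target rising steadily from nothing gives 0.5:

spring: flat 0.420, steady rise 0.210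

noon: flat 1.26, steady rise 0.630

In spring both ways stand below one, so I expect more target. At noon they fall on either side of one, so one of them cheats.

The noon pseudo-first-order time of substrate, with both substrate steps at the charged reagent, is 3.52 h. That is a quarter of the run, and it is shorter than the target's own noon lifetime of 11.9 h, which is itself shorter than the run. Reagent falls as the run goes on and stretches that first time, but a steady rise needs making spread over the whole run. So at noon I reject the steady rise, expect the target to top out inside the run, and commit to O/P near 1.26, with more over-reaction product. This reckoning gives no yields.

The forecast, stepping the equations by hand, gives target for spring and over-reaction product for noon, with target at 30.9% and 22.8%. At noon it says: “Over-reaction product reaches about 0.40 M, so it exceeds target”.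

The simulation gives target for spring and over-reaction product for noon, with target at 31.0% and 23.0%. Spring holds 9.50% over-reaction product, an O/P of 0.307, between 0.210 and 0.420. Noon holds 30.9% over-reaction product, an O/P of 1.35 against B of 1.26, with target at 28.9% after 7.50 h and 23.0% at the end. The spring neighbour charged with 2.7 M of reagent keeps B at 0.420, and its O/P is 0.340.

The rate constants come from no measurement; the run is a simulation.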